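The constants set the terms of this flask: the free base holds a proton more tightly than the nucleophile does, by a gap of 0.669 in the logarithm, and the rate constant of the first step ties the electrophile's decay to free nucleophile.

    electrophile + nucleophile → acid set free + product (k1 = 0.037 M⁻¹ min⁻¹)
    nucleophile + acid set free ⇌ protonated nucleophile, settled at all times (K2 = 3000 M⁻¹)
    acid set free + free base ⇌ salt of the base, settled at all times (K3 = 14000 M⁻¹)
    free base + product ⇌ idle adduct, settled at all times (K4 = 12 M⁻¹)

electrophile 0.050 M; protonated nucleophile 2.00 equiv; time 20 h

- for product the idle adduct is counted in
- the amount of free base is what is sought; it is there from the start
- run time (flask): 20 h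

1. the equivalents of free base at which the part of the electrophile that has reacted at 20 h is just 70%

The logarithm of the electrophile left falls at the rate constant times free nucleophile. Leaving 30.0% is a fall of 1.20. That fall, divided by the rate constant and the time, gives 0.0271 M: the required mean nucleophile, the time-average of free nucleophile that a repeat has to hold.

Now the books of the electrophile, the limiting reagent, with free acid left aside. Of each mole charged, 30.0% stays and 70.0% becomes product. Each mole reacted takes one nucleophile out of the stock charged as protonated nucleophile and sets one acid free, so it passes two protons to the base. The salt therefore takes 0.0700 M, or 1.40 equiv, plus one more proton for each free nucleophile standing. That is the floor of the charge.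

To get a ceiling, close the books with free nucleophile still at the required mean at the end. The salt is then 0.0971 M and the protonated nucleophile 0.0379 M. The two balances leave free base at 0.0149 M, and the idle adduct holds 0.00531 M. The base charge comes to 2.35 equiv. Free nucleophile falls as the run goes on, so its end value lies below the mean and this figure is too high. My own reckoning commits to the logarithmic middle of floor and ceiling, 1.81 equiv, which is a guess inside that bracket and not a solution.

The forecast gives 1.77 equiv, with a range of 1.68 equiv to 1.85 equiv, and says the run “needs a weighted mean free nucleophile of about 0.027 M”. The two figures differ: 1.81 equiv here, 1.77 equiv there.

The flask needs 1.76 equiv. With that charge, the half-life of electrophile by the first step is 8.2 h at 3.97 h and 24 h at 20.0 h. Each half-life gives free nucleophile as ln(2) over the rate constant times the half-life: 0.0380 M at the earlier time and 0.0132 M at the later. The required mean nucleophile, 0.0271 M, lies between them, and the end value is about half of it.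

The numbers are assumed, and the outcome is calculated.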